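Everything rests on cutting the C6–C7 bond of benzene ring A in the 7-methoxycoumarin half (unit A, coumarin numbering). The feature exploited is that C7, C8 and C8a of ring A each bear oxygen, so they map onto the carbonyl carbon and the two alkene carbons of a cyclobutenone made from squaric acid. Thermolysis of a 4-vinylcyclobutenone then builds ring A in one operation as a phenol in which the crowded diaryl ether at C8 is already present and only the C7 hydroxyl is free. The precursor is a racemic cyclobut-2-enone with the 2,6-bis(benzyloxy)-4-isopropoxyphenoxy group on C2, benzyloxy on C3 and vinyl on C4.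

Key step: step 9

Remark: the target has no stereocentre; 10, 11 and 13 are racemic at the sp3 ring carbon, which is destroyed in step 9.
Remark: primed locants (1' to 6') denote the phenoxy ring that becomes unit B, with 1' the ether carbon.
Remark: on a squarate an aryloxy group is a better leaving group than benzyloxy, so the aryl ether bond to the four-membered ring is made by irreversible displacement of chloride (step 5) and not by ester exchange.

Step 1
Reactants: 1 2,4,6-trihydroxybenzaldehyde
Product: 2 2,6-dihydroxy-4-isopropoxybenzaldehyde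
Conditions: iPrOH (1.05 equiv), PPh3, DIAD, THF, 0 °C to rt
Reagents that add atoms: propan-2-ol, CC(C)O
Why: Mitsunobu etherification should alkylate the most acidic phenol, the 4-hydroxyl para to the aldehyde, because the two ortho hydroxyls are hydrogen-bonded to the carbonyl and are weaker nucleophiles.

Step 2
Reactants: 2 2,6-dihydroxy-4-isopropoxybenzaldehyde
Product: 3 2,6-bis(benzyloxy)-4-isopropoxybenzaldehyde
Conditions: BnBr (2.4 equiv), K2CO3, DMF, 60 °C
Reagents that add atoms: benzyl bromide, BrCc1ccccc1
Why: Williamson ether synthesis in a dipolar aprotic solvent with gentle heating overcomes the hydrogen bond of the ortho phenols, as in routine perbenzylation of hydroxybenzaldehydes.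

Step 3
Reactants: 3 2,6-bis(benzyloxy)-4-isopropoxybenzaldehyde
Product: 5 2,6-bis(benzyloxy)-4-isopropoxyphenol, via aryl formate 4 (not isolated)
Conditions: mCPBA, CH2Cl2, 0 °C to rt; NaHCO3 wash; then K2CO3 (cat.), MeOH, rt, under argon
Reagents that add atoms: 3-chloroperbenzoic acid, OOC(=O)c1cccc(Cl)c1
Why: In this Baeyer–Villiger oxidation the electron-rich trialkoxyaryl group migrates in preference to hydrogen to give formate 4, which mild methanolysis cleaves to the phenol without touching the ethers.

Step 4
Reactants: 6 squaric acid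
Product: 7 3,4-dichlorocyclobut-3-ene-1,2-dione
Conditions: SOCl2 (2.2 equiv), DMF (cat.), toluene, 80 °C
Reagents that add atoms: thionyl chloride, O=S(Cl)Cl
Why: DMF-catalysed chlorination of the two vinylogous acid hydroxyls is the standard acid-to-acid-chloride conversion for squaric acid.

Step 5
Reactants: 7 3,4-dichlorocyclobut-3-ene-1,2-dione; 5 2,6-bis(benzyloxy)-4-isopropoxyphenol
Product: 9 3-(benzyloxy)-4-[2,6-bis(benzyloxy)-4-isopropoxyphenoxy]cyclobut-3-ene-1,2-dione, via benzyl ester chloride 8 (not isolated)
Conditions: BnOH (1.0 equiv), iPr2NEt (1.0 equiv), CH2Cl2, −78 °C; then 5, iPr2NEt, −78 to 0 °C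
Reagents that add atoms: benzyl alcohol, OCc1ccccc1
Why: Two successive addition–elimination reactions at vinylogous acid chloride carbons should give 9, since the benzyloxy group of 8 slows the second carbon enough for mono-substitution and the phenoxide of 5 then displaces the remaining chloride irreversibly.

Step 6
Reactants: 9 3-(benzyloxy)-4-[2,6-bis(benzyloxy)-4-isopropoxyphenoxy]cyclobut-3-ene-1,2-dione
Product: 10 racemic 3-(benzyloxy)-2-[2,6-bis(benzyloxy)-4-isopropoxyphenoxy]-4-hydroxycyclobut-2-en-1-one
Conditions: LiAlH(OtBu)3 (1.1 equiv), THF, −78 °C; pH 7 buffer quench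
Reagents that add atoms: none
Why: Carbonyl 1,2-reduction by the bulky mild hydride should occur at the carbonyl next to the benzyloxy carbon, which is vinylogous to the weakly donating aryloxy group and so is both the more electrophilic and the less hindered one; the new stereocentre is formed racemic and needs no control.

Step 7
Reactants: 10 racemic 3-(benzyloxy)-2-[2,6-bis(benzyloxy)-4-isopropoxyphenoxy]-4-hydroxycyclobut-2-en-1-one
Product: 11 racemic 3-(benzyloxy)-2-[2,6-bis(benzyloxy)-4-isopropoxyphenoxy]-4-chlorocyclobut-2-en-1-one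
Conditions: SOCl2 (1.1 equiv), pyridine (1.2 equiv), CH2Cl2, −20 to 0 °C; non-aqueous work-up, used crude
Reagents that add atoms: thionyl chloride, O=S(Cl)Cl
Why: Deoxychlorination of the allylic-type alcohol with pyridine-buffered thionyl chloride should end at the 4-chloride, because chloride return at the aryloxy-bearing terminus is reversible and the conjugated vinylogous ester is the stable isomer; the stereocentre stays racemic.

Step 8
Reactants: 11 racemic 3-(benzyloxy)-2-[2,6-bis(benzyloxy)-4-isopropoxyphenoxy]-4-chlorocyclobut-2-en-1-one; 12 tributyl(vinyl)stannane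
Product: 13 racemic 3-(benzyloxy)-2-[2,6-bis(benzyloxy)-4-isopropoxyphenoxy]-4-vinylcyclobut-2-en-1-one
Conditions: Pd2(dba)3 (2.5 mol%), tri(2-furyl)phosphine (10 mol%), THF, 23 °C; short silica plug, used at once
Reagents that add atoms: none
Why: In this Stille coupling of an allylic-type chloride, zerovalent palladium inserts into the strained C4–Cl bond and reductive elimination at the secondary carbon C4 keeps the conjugated enone, while the weakly bound furylphosphine allows ambient temperature so that the product is not yet ring-expanded; it is formed racemic.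

Step 9
Reactants: 13 racemic 3-(benzyloxy)-2-[2,6-bis(benzyloxy)-4-isopropoxyphenoxy]-4-vinylcyclobut-2-en-1-one
Product: 16 3-(benzyloxy)-2-[2,6-bis(benzyloxy)-4-isopropoxyphenoxy]phenol, via dienylketene 14 (not isolated), via cyclohexadienone 15 (not isolated)
Conditions: toluene (0.02 M, degassed), 100 °C
Reagents that add atoms: none
Why: Heat opens the C1–C4 bond of 13 in a conrotatory four-electron electrocyclic reaction to vinylketene 14, whose ketene carbon (future C7) bonds to the terminal vinyl carbon (future C6) to give dienone 15, and enolisation then gives phenol 16. The closest known reaction type is the thermal ring expansion of 4-alkenyl- and 4-arylcyclobutenones to phenols through dienylketenes. Ring A, the only ring formed, closes by a thermally allowed disrotatory six-electron electrocyclisation to a six-membered carbocycle. No stereocentre is created, and the single stereocentre of racemic 13 (C4, future C4a) is erased on aromatisation. The step needs the ketene to close on the vinyl group instead of being trapped or dimerising, and this is secured because ring opening is reversible: the isomer with vinyl turned away from the ketene can only revert to 13, while the isomer with the two groups cis is removed for good by closure and aromatisation in a dilute, nucleophile-free medium. The oxygen pattern needs no control, since C2 (aryloxy) and C3 (benzyloxy) of 13 end up as C8 and C8a and C4 as C4a.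

Step 10
Reactants: 16 3-(benzyloxy)-2-[2,6-bis(benzyloxy)-4-isopropoxyphenoxy]phenol
Product: 17 1,3-bis(benzyloxy)-2-[2-(benzyloxy)-6-methoxyphenoxy]-5-isopropoxybenzene
Conditions: MeI, K2CO3, acetone, 50 °C
Reagents that add atoms: iodomethane, CI
Why: Williamson methylation of the only free phenol fixes the C7 methoxy group.

Step 11
Reactants: 17 1,3-bis(benzyloxy)-2-[2-(benzyloxy)-6-methoxyphenoxy]-5-isopropoxybenzene
Product: 18 2-(2-hydroxy-6-methoxyphenoxy)-5-isopropoxybenzene-1,3-diol
Conditions: H2 (1 atm), 10% Pd/C, EtOAc–EtOH, rt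
Reagents that add atoms: none
Why: Catalytic hydrogenolysis cleaves the three benzyl aryl ethers and leaves the methyl, isopropyl and diaryl ethers untouched.

Step 12
Reactants: 18 2-(2-hydroxy-6-methoxyphenoxy)-5-isopropoxybenzene-1,3-diol
Product: 19 3-(3-formyl-2-hydroxy-6-methoxyphenoxy)-2,4-dihydroxy-6-isopropoxybenzaldehyde
Conditions: MgCl2 (anhydrous, 5 equiv), Et3N (12 equiv), (CH2O)n (6 equiv), MeCN, 80 °C; 1 M HCl work-up
Reagents that add atoms: paraformaldehyde (as formaldehyde), C=O
Why: Magnesium-mediated ortho-formylation of phenols (MgCl2/Et3N, formaldehyde bound to the phenoxide, then hydride transfer to a second formaldehyde) puts CHO only ortho to OH, where ring A has one free carbon (C4a) and ring B two equivalent ones, and the first formyl group on ring B should slow a second entry there because it turns the remaining phenoxide into a vinylogous carboxylate.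

Step 13
Reactants: 19 3-(3-formyl-2-hydroxy-6-methoxyphenoxy)-2,4-dihydroxy-6-isopropoxybenzaldehyde
Product: 21 7-hydroxy-5-isopropoxy-8-[(7-methoxy-2-oxo-2H-chromen-8-yl)oxy]-2H-chromen-2-one, via bis-cinnamate diester 20 (not isolated)
Conditions: Ph3P=CHCO2Et (4 equiv), N,N-diethylaniline, 200 °C
Reagents that add atoms: ethyl (triphenylphosphoranylidene)acetate, CCOC(=O)C=P(c1ccccc1)(c1ccccc1)c1ccccc1
Why: Twofold Wittig olefination with the stabilised ylide gives 20, which at this temperature isomerises and lactonises onto the ortho phenols, and in ring B the only free hydroxyl beside the side chain is the 2'-OH because the other neighbour is the isopropyl ether, so the pyranone closes toward the ether-bearing carbon.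

Step 14
Reactants: 21 7-hydroxy-5-isopropoxy-8-[(7-methoxy-2-oxo-2H-chromen-8-yl)oxy]-2H-chromen-2-one
Product: 22 5,7-dihydroxy-8-[(7-methoxy-2-oxo-2H-chromen-8-yl)oxy]-2H-chromen-2-one (target)
Conditions: BCl3 (1 M in CH2Cl2, 4 equiv), CH2Cl2, −78 to 0 °C; MeOH then water
Reagents that add atoms: none
Why: Lewis acid dealkylation with BCl3 cleaves the secondary isopropyl aryl ether much faster than the methyl ether and should leave the lactones and the diaryl ether intact.

Compound list
1 | 2,4,6-trihydroxybenzaldehyde | O=Cc1c(O)cc(O)cc1O | starting material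
2 | 2,6-dihydroxy-4-isopropoxybenzaldehyde | O=Cc1c(O)cc(OC(C)C)cc1O | intermediate
3 | 2,6-bis(benzyloxy)-4-isopropoxybenzaldehyde | O=Cc1c(OCc2ccccc2)cc(OC(C)C)cc1OCc1ccccc1 | intermediate
4 | 2,6-bis(benzyloxy)-4-isopropoxyphenyl formate | O=COc1c(OCc2ccccc2)cc(OC(C)C)cc1OCc1ccccc1 | intermediate
5 | 2,6-bis(benzyloxy)-4-isopropoxyphenol | Oc1c(OCc2ccccc2)cc(OC(C)C)cc1OCc1ccccc1 | intermediate
6 | squaric acid | O=C1C(O)=C(O)C1=O | starting material
7 | 3,4-dichlorocyclobut-3-ene-1,2-dione | O=C1C(Cl)=C(Cl)C1=O | intermediate
8 | 3-(benzyloxy)-4-chlorocyclobut-3-ene-1,2-dione | O=C1C(Cl)=C(OCc2ccccc2)C1=O | intermediate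
9 | 3-(benzyloxy)-4-[2,6-bis(benzyloxy)-4-isopropoxyphenoxy]cyclobut-3-ene-1,2-dione | O=C1C(=O)C(OCc2ccccc2)=C1Oc1c(OCc2ccccc2)cc(OC(C)C)cc1OCc1ccccc1 | intermediate
10 | racemic 3-(benzyloxy)-2-[2,6-bis(benzyloxy)-4-isopropoxyphenoxy]-4-hydroxycyclobut-2-en-1-one | OC1C(OCc2ccccc2)=C(Oc2c(OCc3ccccc3)cc(OC(C)C)cc2OCc2ccccc2)C1=O | intermediate
11 | racemic 3-(benzyloxy)-2-[2,6-bis(benzyloxy)-4-isopropoxyphenoxy]-4-chlorocyclobut-2-en-1-one | ClC1C(OCc2ccccc2)=C(Oc2c(OCc3ccccc3)cc(OC(C)C)cc2OCc2ccccc2)C1=O | intermediate
12 | tributyl(vinyl)stannane | C=C[Sn](CCCC)(CCCC)CCCC | starting material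
13 | racemic 3-(benzyloxy)-2-[2,6-bis(benzyloxy)-4-isopropoxyphenoxy]-4-vinylcyclobut-2-en-1-one | C=CC1C(OCc2ccccc2)=C(Oc2c(OCc3ccccc3)cc(OC(C)C)cc2OCc2ccccc2)C1=O | intermediate
14 | (3E)-3-(benzyloxy)-2-[2,6-bis(benzyloxy)-4-isopropoxyphenoxy]hexa-1,3,5-trien-1-one (ketene carbon and vinyl group cis across C3=C4) | O=C=C(Oc1c(OCc2ccccc2)cc(OC(C)C)cc1OCc1ccccc1)/C(OCc1ccccc1)=C\C=C | intermediate
15 | 3-(benzyloxy)-2-[2,6-bis(benzyloxy)-4-isopropoxyphenoxy]cyclohexa-2,4-dien-1-one | O=C1CC=CC(OCc2ccccc2)=C1Oc1c(OCc2ccccc2)cc(OC(C)C)cc1OCc1ccccc1 | intermediate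
16 | 3-(benzyloxy)-2-[2,6-bis(benzyloxy)-4-isopropoxyphenoxy]phenol | Oc1cccc(OCc2ccccc2)c1Oc1c(OCc2ccccc2)cc(OC(C)C)cc1OCc1ccccc1 | intermediate
17 | 1,3-bis(benzyloxy)-2-[2-(benzyloxy)-6-methoxyphenoxy]-5-isopropoxybenzene | COc1cccc(OCc2ccccc2)c1Oc1c(OCc2ccccc2)cc(OC(C)C)cc1OCc1ccccc1 | intermediate
18 | 2-(2-hydroxy-6-methoxyphenoxy)-5-isopropoxybenzene-1,3-diol | COc1cccc(O)c1Oc1c(O)cc(OC(C)C)cc1O | intermediate
19 | 3-(3-formyl-2-hydroxy-6-methoxyphenoxy)-2,4-dihydroxy-6-isopropoxybenzaldehyde | COc1ccc(C=O)c(O)c1Oc1c(O)cc(OC(C)C)c(C=O)c1O | intermediate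
20 | ethyl (E)-3-{3-[3-((E)-3-ethoxy-3-oxoprop-1-enyl)-2-hydroxy-6-methoxyphenoxy]-2,4-dihydroxy-6-isopropoxyphenyl}acrylate | COc1ccc(/C=C/C(=O)OCC)c(O)c1Oc1c(O)cc(OC(C)C)c(/C=C/C(=O)OCC)c1O | intermediate
21 | 7-hydroxy-5-isopropoxy-8-[(7-methoxy-2-oxo-2H-chromen-8-yl)oxy]-2H-chromen-2-one | COc1ccc2ccc(=O)oc2c1Oc1c(O)cc(OC(C)C)c2ccc(=O)oc12 | intermediate
22 | 5,7-dihydroxy-8-[(7-methoxy-2-oxo-2H-chromen-8-yl)oxy]-2H-chromen-2-one | COc1ccc2ccc(=O)oc2c1Oc1c(O)cc(O)c2ccc(=O)oc12 | target

Total step count: 14.
Longest linear sequence: 13 steps (steps 1 to 3 and 5 to 14); step 4 is the one-step squarate branch that joins at step 5.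

Steps most likely to fail

Step 7. The activated hydroxyl may ionise to the oxocyclobutenyl cation, which can lose the aryloxy group on contact with moisture, take up chloride at the wrong allylic terminus, or decompose during isolation. The fallback avoids the chloride altogether and sets out from 10. Acetylation under basic conditions (Ac2O, Et3N, DMAP cat., CH2Cl2, −20 °C) should give racemic 2-(benzyloxy)-3-[2,6-bis(benzyloxy)-4-isopropoxyphenoxy]-4-oxocyclobut-2-en-1-yl acetate F1. F1 would then be coupled directly with 12 as an allylic acetate Stille coupling (Pd2(dba)3, tri(2-furyl)phosphine, LiCl, DMF, rt), returning to the route at 13.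

Step 12. Formylation may be uneven: a second formyl group may enter ring B before ring A has reacted, the reaction may stall at a mono-aldehyde, or phenols may be methoxymethylated on long heating. The fallback sets out from 17 and installs the two formyl groups by different mechanisms. Vilsmeier–Haack formylation (POCl3, DMF, 0 °C to rt) should attack only the phloroglucinol-type ring B, at one of its two equivalent free positions, and stop after one entry, giving 2,4-bis(benzyloxy)-3-[2-(benzyloxy)-6-methoxyphenoxy]-6-isopropoxybenzaldehyde F2. Hydrogenolysis as in step 11, stopped after three equivalents of hydrogen, would give 2,4-dihydroxy-3-(2-hydroxy-6-methoxyphenoxy)-6-isopropoxybenzaldehyde F3. The magnesium-mediated ortho-formylation then has to functionalise ring A only and returns to the route at 19.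

Step 5. Control over which nucleophile enters at which carbon may be lost: the dichloride may be benzyloxylated twice, leftover dichloride may consume the phenol, or the electron-rich ring of 5 may be C-acylated. The fallback sets out from 7 and 5 and inverts the order of bond formation, with isolation in between. The sodium salt of 5 (NaH, THF) is added slowly to an excess of 7 at −78 °C to give 3-[2,6-bis(benzyloxy)-4-isopropoxyphenoxy]-4-chlorocyclobut-3-ene-1,2-dione F4, which is freed from excess 7 and then treated with BnOH and iPr2NEt in CH2Cl2 at −40 °C, returning to the route at 9.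

Further compounds
F1 | step 7 | racemic 2-(benzyloxy)-3-[2,6-bis(benzyloxy)-4-isopropoxyphenoxy]-4-oxocyclobut-2-en-1-yl acetate | CC(=O)OC1C(OCc2ccccc2)=C(Oc2c(OCc3ccccc3)cc(OC(C)C)cc2OCc2ccccc2)C1=O
F2 | step 12 | 2,4-bis(benzyloxy)-3-[2-(benzyloxy)-6-methoxyphenoxy]-6-isopropoxybenzaldehyde | COc1cccc(OCc2ccccc2)c1Oc1c(OCc2ccccc2)cc(OC(C)C)c(C=O)c1OCc1ccccc1
F3 | step 12 | 2,4-dihydroxy-3-(2-hydroxy-6-methoxyphenoxy)-6-isopropoxybenzaldehyde | COc1cccc(O)c1Oc1c(O)cc(OC(C)C)c(C=O)c1O
F4 | step 5 | 3-[2,6-bis(benzyloxy)-4-isopropoxyphenoxy]-4-chlorocyclobut-3-ene-1,2-dione | O=C1C(=O)C(Cl)=C1Oc1c(OCc2ccccc2)cc(OC(C)C)cc1OCc1ccccc1
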